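**Retrosynthetic overview**

1. Feature used: on the tribromophenol ring (ring B: C1–OH, C2–OAr, C3/C4/C6–Br) the ether carbon C2 lies between C1–OH and C3–Br, and on the other ring (ring A) the ether oxygen is ortho to the free OH. An ester from that ring-A OH to a carboxyl carbon placed on C3 therefore holds the second ring-A oxygen over C2.
2. C3–Br ⇐ C3–NH2 (Sandmeyer) ⇐ C3–CONH2 (Hofmann) ⇐ ammonolysis of the lactone of a dibenzo[b,e][1,4]dioxepin-11-one (depsidone). Ring-A Br ⇐ para-bromination of the phenol that the lactone opening sets free.
3. Key disconnection: diaryl ether O–C2 bond and the seven-membered ring ⇐ anodic intramolecular phenol O–C coupling of the depside 2-hydroxyphenyl 2,4-dibromo-5-hydroxybenzoate.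
4. Depside ⇐ ester of 2,4-dibromo-5-methoxybenzoic acid (from 3-methoxybenzoic acid) with 2-methoxyphenol, then double O-demethylation.
5. Ring order: both benzene rings are bought. The only ring formed is the seven-membered lactone (step 4), opened again in step 5 once it has delivered the ether bond.

Key step: step 4

**Remarks on the chemistry**

- The target has no stereocentre and is achiral, so no stereocontrol is needed.
- Ring A carries no bromine until step 6. A brominated catechol mono-ester can shift its acyl group between the two oxygens and would scramble the ether position, whereas for the unsubstituted catechol ester the shift is degenerate. The bromine then enters para to the hydroxyl freed from the ester, which is its place in the target.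
- The carboxyl carbon is exchanged for bromine through amide and amine, not by radical bromodecarboxylation. Aroyloxyl radicals of 2-aryloxybenzoic acids are prone to a 1,5-aryl shift from ether oxygen to carboxyl oxygen, which would destroy the diaryl ether.

**Route**

Step 1
Reactants: 1 3-methoxybenzoic acid
Product: 2 2,4-dibromo-5-methoxybenzoic acid
Conditions: Br2 (2.5 equiv), AcOH, 70 °C
Reagents that add atoms: bromine, BrBr
Why: Electrophilic aromatic bromination directed by the methoxy group should put the first bromine para to OMe and the second at the open ortho position, while the carbon between OMe and CO2H is shielded and the dibromo acid is too deactivated to react further.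

Step 2
Reactants: 2 2,4-dibromo-5-methoxybenzoic acid; 3 2-methoxyphenol
Product: 5 2-methoxyphenyl 2,4-dibromo-5-methoxybenzoate, via aroyl chloride 4 (not isolated)
Conditions: (COCl)2, DMF (cat.), CH2Cl2, 0 °C → rt; evaporate; then 3, Et3N, DMAP (cat.), CH2Cl2, 0 °C → rt
Reagents that add atoms: none
Why: Acid chloride formation (Vilsmeier-type activation) followed by DMAP-catalysed O-acylation of the only hydroxyl present should give the aryl ester, the single ortho bromine not blocking the acyl carbon.

Step 3
Reactants: 5 2-methoxyphenyl 2,4-dibromo-5-methoxybenzoate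
Product: 6 2-hydroxyphenyl 2,4-dibromo-5-hydroxybenzoate
Conditions: BBr3 (5 equiv), CH2Cl2, −78 → 0 °C; ice-cold 1 M HCl
Reagents that add atoms: none
Why: Lewis-acid aryl methyl ether cleavage with BBr3 proceeds by bromide attack on the boron-complexed O–CH3 groups, a path the aryl ester does not have, so the ester should survive at or below 0 °C, and any acyl shift on the unsubstituted catechol returns the same compound.

Step 4
Reactants: 6 2-hydroxyphenyl 2,4-dibromo-5-hydroxybenzoate
Product: 8 1,3-dibromo-4-hydroxy-11H-dibenzo[b,e][1,4]dioxepin-11-one, via dienone tautomer 7 (not isolated)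
Conditions: constant-current electrolysis (BDD anode, Pt cathode, undivided cell, 1 mA cm⁻², 2.1 F mol⁻¹); 6 (2 mM), Bu4NPF6 (0.05 M), 2,6-lutidine (2 equiv), HFIP, 20 °C
Reagents that add atoms: none
Why: Two electrons and two protons are removed at the anode: the benzoate-ring phenol, expected to be the more acidic OH and hydrogen-bonded to lutidine, should be oxidised through its phenoxyl radical to a phenoxonium ion with positive charge on the two bromine-bearing carbons and on the one hydrogen-bearing carbon between C–OH and the acyl-bearing carbon; the catechol OH adds to that carbon and the 2,4-cyclohexadienone 7 enolises to 8. The closest known reaction types are the oxidative depside-to-depsidone phenol coupling and the anodic diaryl ether synthesis from bromophenols. The seven-membered dioxepinone closes by O-attack on an sp2 carbon lying inside the new ring (formally 7-endo), from the s-cis rotamer of the ester. No stereocentre remains, since the sp3 carbon of 7 is lost on enolisation. The step needs O–C bonding at the hydrogen-bearing carbon and not at the bromine-bearing carbon para to the phenol oxygen, the only other site the tether can reach: addition at C–H aromatises irreversibly by proton loss, whereas the ipso adduct cannot aromatise and can revert. C–C coupling would need a meta-bridged ring, dimerisation is held back by dilution in HFIP, and the hindered lutidine should not add to the cation.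

Step 5
Reactants: 8 1,3-dibromo-4-hydroxy-11H-dibenzo[b,e][1,4]dioxepin-11-one
Product: 9 4,6-dibromo-3-hydroxy-2-(2-hydroxyphenoxy)benzamide
Conditions: NH3 (liq., excess), THF, −33 °C → rt (sealed); evaporate; dilute citric acid wash
Reagents that add atoms: ammonia, N
Why: Ammonolysis of an activated phenolic lactone (ester aminolysis with a phenoxide leaving group) should open the ring to the primary amide and free the ring-A hydroxyl, never passing through a free acid that could relactonise.

Step 6
Reactants: 9 4,6-dibromo-3-hydroxy-2-(2-hydroxyphenoxy)benzamide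
Product: 10 4,6-dibromo-2-(5-bromo-2-hydroxyphenoxy)-3-hydroxybenzamide
Conditions: NBS (1.0 equiv), MeCN, −20 → 0 °C
Reagents that add atoms: N-bromosuccinimide, O=C1CCC(=O)N1Br
Why: Electrophilic aromatic bromination directed by the free ring-A hydroxyl should go para to that OH, as 2-methoxyphenol gives its 4-bromo derivative, while the ring-B phenol has no free ortho or para position.

Step 7
Reactants: 10 4,6-dibromo-2-(5-bromo-2-hydroxyphenoxy)-3-hydroxybenzamide
Product: 11 4,6-dibromo-2-(5-bromo-2-methoxyphenoxy)-3-methoxybenzamide
Conditions: MeI (3 equiv), K2CO3 (3 equiv), DMF, rt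
Reagents that add atoms: iodomethane, CI
Why: Williamson O-methylation of both phenoxides should leave the primary amide untouched (not deprotonated by K2CO3), and methyl ethers are chosen because they survive hypochlorite/NaOH and diazotisation.

Step 8
Reactants: 11 4,6-dibromo-2-(5-bromo-2-methoxyphenoxy)-3-methoxybenzamide
Product: 14 4,6-dibromo-2-(5-bromo-2-methoxyphenoxy)-3-methoxyaniline, via N-chloroamide 12 (not isolated), via aryl isocyanate 13 (not isolated)
Conditions: NaOCl (aq., 1.2 equiv), NaOH (aq.), 1,4-dioxane, 0 → 70 °C
Reagents that add atoms: none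
Why: Hofmann rearrangement (N-chlorination, deprotonation, 1,2-aryl shift to the isocyanate, hydrolysis and loss of CO2) should give the aniline, since di-ortho-substituted benzamides rearrange readily and no aroyloxyl radical is formed.

Step 9
Reactants: 14 4,6-dibromo-2-(5-bromo-2-methoxyphenoxy)-3-methoxyaniline
Product: 16 1,2,5-tribromo-3-(5-bromo-2-methoxyphenoxy)-4-methoxybenzene, via arenediazonium salt 15 (not isolated)
Conditions: t-BuONO (1.5 equiv), CuBr2 (1.2 equiv), MeCN, 0 → 60 °C
Reagents that add atoms: copper(II) bromide, Br[Cu]Br
Why: Sandmeyer bromination in its anhydrous alkyl nitrite/CuBr2 form diazotises the weakly basic hindered aniline in situ, and bromine-atom transfer from CuBr2 to the aryl radical should outrun its cyclisation onto the neighbouring ring.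

Step 10
Reactants: 16 1,2,5-tribromo-3-(5-bromo-2-methoxyphenoxy)-4-methoxybenzene
Product: 17 3,4,6-tribromo-2-(5-bromo-2-hydroxyphenoxy)phenol (CNP0307618.0)
Conditions: BBr3 (4 equiv), CH2Cl2, −78 °C → rt; H2O
Reagents that add atoms: none
Why: BBr3 cleavage of both aryl methyl ethers should leave the diaryl ether and the aryl bromides intact, the usual last step for hydroxylated polybrominated diphenyl ethers.

**Compound list**

1 | 3-methoxybenzoic acid | COc1cccc(C(=O)O)c1 | starting material
2 | 2,4-dibromo-5-methoxybenzoic acid | COc1cc(C(=O)O)c(Br)cc1Br | intermediate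
3 | 2-methoxyphenol | COc1ccccc1O | starting material
4 | 2,4-dibromo-5-methoxybenzoyl chloride (not isolated) | COc1cc(C(=O)Cl)c(Br)cc1Br | intermediate
5 | 2-methoxyphenyl 2,4-dibromo-5-methoxybenzoate | COc1ccccc1OC(=O)c1cc(OC)c(Br)cc1Br | intermediate
6 | 2-hydroxyphenyl 2,4-dibromo-5-hydroxybenzoate (depside, key-step precursor) | O=C(Oc1ccccc1O)c1cc(O)c(Br)cc1Br | intermediate
7 | 1,3-dibromo-4aH-dibenzo[b,e][1,4]dioxepine-4,11-dione (keto tautomer of 8, racemic at C4a, not isolated) | O=C1Oc2ccccc2OC2C1=C(Br)C=C(Br)C2=O | intermediate
8 | 1,3-dibromo-4-hydroxy-11H-dibenzo[b,e][1,4]dioxepin-11-one (depsidone, key-step product) | O=C1Oc2ccccc2Oc2c(O)c(Br)cc(Br)c21 | intermediate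
9 | 4,6-dibromo-3-hydroxy-2-(2-hydroxyphenoxy)benzamide | NC(=O)c1c(Br)cc(Br)c(O)c1Oc1ccccc1O | intermediate
10 | 4,6-dibromo-2-(5-bromo-2-hydroxyphenoxy)-3-hydroxybenzamide | NC(=O)c1c(Br)cc(Br)c(O)c1Oc1cc(Br)ccc1O | intermediate
11 | 4,6-dibromo-2-(5-bromo-2-methoxyphenoxy)-3-methoxybenzamide | NC(=O)c1c(Br)cc(Br)c(OC)c1Oc1cc(Br)ccc1OC | intermediate
12 | N-chloro-4,6-dibromo-2-(5-bromo-2-methoxyphenoxy)-3-methoxybenzamide (not isolated) | ClNC(=O)c1c(Br)cc(Br)c(OC)c1Oc1cc(Br)ccc1OC | intermediate
13 | 4,6-dibromo-2-(5-bromo-2-methoxyphenoxy)-3-methoxyphenyl isocyanate (not isolated) | O=C=Nc1c(Br)cc(Br)c(OC)c1Oc1cc(Br)ccc1OC | intermediate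
14 | 4,6-dibromo-2-(5-bromo-2-methoxyphenoxy)-3-methoxyaniline | Nc1c(Br)cc(Br)c(OC)c1Oc1cc(Br)ccc1OC | intermediate
15 | 4,6-dibromo-2-(5-bromo-2-methoxyphenoxy)-3-methoxybenzenediazonium bromide (not isolated) | N#[N+]c1c(Br)cc(Br)c(OC)c1Oc1cc(Br)ccc1OC.[Br-] | intermediate
16 | 1,2,5-tribromo-3-(5-bromo-2-methoxyphenoxy)-4-methoxybenzene | COc1ccc(Br)cc1Oc1c(OC)c(Br)cc(Br)c1Br | intermediate
17 | 3,4,6-tribromo-2-(5-bromo-2-hydroxyphenoxy)phenol | Oc1ccc(Br)cc1Oc1c(O)c(Br)cc(Br)c1Br | target

**Step count and risks**

Total step count: 10. Longest linear sequence: 10 steps (1 → 17); 3 enters in step 2.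

Steps most likely to fail:

Step 4. Before the s-cis ester rotamer closes the ring, the oxidised depside may be consumed in three ways: intermolecular phenol coupling, ipso attack of the catechol oxygen at the bromine-bearing carbon para to the phenol oxygen with loss of bromide, or over-oxidation of the more electron-rich product. The fallback builds the ether bond without any oxidation. It sets out from 1 and 3 and comes back at 8. Directed ortho-lithiation of 1 between carboxylate and methoxy (LiTMP, THF) should give lithium 2-lithio-3-methoxybenzoate F1 (not isolated), and iodine quench should give 2-iodo-3-methoxybenzoic acid F2. Carboxylate-assisted Ullmann condensation of F2 with 3 (CuI, K2CO3, pyridine/DMF, 110 °C) should give 3-methoxy-2-(2-methoxyphenoxy)benzoic acid F3. BBr3 should then give 3-hydroxy-2-(2-hydroxyphenoxy)benzoic acid F4, and DCC lactonisation at high dilution should give 4-hydroxy-11H-dibenzo[b,e][1,4]dioxepin-11-one F5. NBS (2 equiv) should brominate only the free-phenol ring, ortho and para to its OH, to give 8.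

Step 9. The aryl radical formed on loss of nitrogen sits ortho to the aryloxy group and may cyclise onto ring A (Pschorr-type dibenzofuran formation) or be reduced by hydrogen abstraction instead of taking up bromine. The fallback avoids amine, diazonium and aryl radical. It sets out from 11 and comes back at 16. Nitrosative hydrolysis of the hindered amide (NaNO2, H2SO4/AcOH, 0 → 50 °C) should give 4,6-dibromo-2-(5-bromo-2-methoxyphenoxy)-3-methoxybenzoic acid F6. Base-mediated ipso-bromodecarboxylation (Bu4NBr3, K3PO4, MeCN, 100 °C), a non-radical decarboxylative bromination known for ortho-substituted alkoxybenzoic acids, should then give 16.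

Step 6. Bromination may not stop at one bromine, or may enter ortho instead of para to the ring-A hydroxyl, giving isomers that would be carried to the end. The fallback fixes the bromine position by the choice of phenol instead of by substitution. It sets out from 4 and comes back at 10. Acylation of commercial 4-bromo-2-methoxyphenol (COc1cc(Br)ccc1O) with 4 (Et3N, DMAP) should give 4-bromo-2-methoxyphenyl 2,4-dibromo-5-methoxybenzoate F7, and BBr3 should give 4-bromo-2-hydroxyphenyl 2,4-dibromo-5-hydroxybenzoate F8. Anodic closure as in step 4 follows, but in a divided cell and without base, so that no ring-A phenolate forms and the acyl group stays on the oxygen para to bromine. It should pass through 1,3,7-tribromo-4aH-dibenzo[b,e][1,4]dioxepine-4,11-dione F9 (not isolated) to 1,3,7-tribromo-4-hydroxy-11H-dibenzo[b,e][1,4]dioxepin-11-one F10. Ammonolysis as in step 5 then gives 10.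

**Further compounds**

F1 | step 4 | lithium 2-lithio-3-methoxybenzoate (not isolated) | [Li]c1c(OC)cccc1C(=O)O[Li]
F2 | step 4 | 2-iodo-3-methoxybenzoic acid | COc1cccc(C(=O)O)c1I
F3 | step 4 | 3-methoxy-2-(2-methoxyphenoxy)benzoic acid | COc1ccccc1Oc1c(OC)cccc1C(=O)O
F4 | step 4 | 3-hydroxy-2-(2-hydroxyphenoxy)benzoic acid | Oc1ccccc1Oc1c(O)cccc1C(=O)O
F5 | step 4 | 4-hydroxy-11H-dibenzo[b,e][1,4]dioxepin-11-one | O=C1Oc2ccccc2Oc2c(O)cccc21
F6 | step 9 | 4,6-dibromo-2-(5-bromo-2-methoxyphenoxy)-3-methoxybenzoic acid | OC(=O)c1c(Br)cc(Br)c(OC)c1Oc1cc(Br)ccc1OC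
F7 | step 6 | 4-bromo-2-methoxyphenyl 2,4-dibromo-5-methoxybenzoate | COc1cc(Br)ccc1OC(=O)c1cc(OC)c(Br)cc1Br
F8 | step 6 | 4-bromo-2-hydroxyphenyl 2,4-dibromo-5-hydroxybenzoate | O=C(Oc1ccc(Br)cc1O)c1cc(O)c(Br)cc1Br
F9 | step 6 | 1,3,7-tribromo-4aH-dibenzo[b,e][1,4]dioxepine-4,11-dione (not isolated) | O=C1Oc2ccc(Br)cc2OC2C1=C(Br)C=C(Br)C2=O
F10 | step 6 | 1,3,7-tribromo-4-hydroxy-11H-dibenzo[b,e][1,4]dioxepin-11-one | O=C1Oc2ccc(Br)cc2Oc2c(O)c(Br)cc(Br)c21
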